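The numbers of this flask come from no measurement, and the outcome is calculated.

I began from a ratio: how fast starting material, as charged, takes up dissolved reagent against how fast the gas refills the solution.

    starting material + reagent → single product (k1 = 210 M⁻¹ h⁻¹)
    reagent + single product → double product (k2 = 84 M⁻¹ h⁻¹)
    reagent + double product → triple product (k3 = 270 M⁻¹ h⁻¹)
    gas ⇌ reagent, rate k4*(csat - [reagent]) (k4 = 5.7 h⁻¹, csat = 2.6 mM)

starting material 0.074 M; gas 2.6 mM (held); time 6.0 h

- at the start none of reagent is dissolved
- run time (flask): 6.0 h

- triple product at 6.0 h, in percent of the starting material charged
- the change that raises the amount of triple product at 6.0 h, in percent of the starting material charged most ("none" if none brings more than 2 percentage points) (north-west / east / none)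
- amount of triple product at 6.0 h, in percent of the starting material charged, after east

- north-west: doubling the transfer coefficient of step 4, all else as stated
- east: doubling the saturation concentration of gas, all else as stated

In this flask that ratio was 2.73, so the drain was faster than the refill. I therefore took c(reagent) to sit at a resting state of saturation divided by one plus the ratio, 0.698 mM, counting the drain by the first step and no other. Starting material then falls pseudo-first-order, with a half-life of 4.73 h. The number I carried, 1.27, is the count of those half-lives that fit into the run, and by my reckoning it leaves 41.5% of the starting material. Triple product lies two steps further on, so I expected little of it, but I put no figure on it. North-west took the count to 2.00 and east to 2.54, which is higher, so I chose east.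

The forecast, which began "Treat the dissolved reagent as quasi-steady", gave 4.7% (4.2% to 5.2%), then east, and 24.8% after east (23.5% to 26%). The simulation gave 4.67%, then east, with a gain of 20 percentage points against 8.5 points for north-west, and 24.8% after east.

The main reason for so little triple product in this flask was the hour of the reading: it held 4.67% at 6.0 h and >99.9% at 60.0 h. My 1.27 half-lives had promised 41.5% of the starting material, and the flask held 36%. The neighbouring flask, charged with 0.018 M, counts 2.84 half-lives, which leaves 14.0%; it held 11%, with 23.6% triple product.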